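The route rests on disconnecting the chromone at C4–C4a. In the target the bridging methylene sits on C6 of the chromone benzo ring, para to C8a–O1 and flanked by O5 and O7. The aryl ether from which the pyranone is built therefore has a mirror plane through O1 and the bridge carbon, and its two ortho carbons are equivalent. A β-aryloxycrotonic acid carrying the complete diarylmethane and the (R)-isochromanone (isochromanone phenols as isopropyl ethers, chromone oxygens as methyl ethers) is activated as a mixed anhydride and acylates that ring, closing the pyranone in one operation with no regiochemical question. Boron trichloride then unmasks the three phenols.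

Key step: step 8

Remark 1: base-mediated addition of a phenol to a but-2-ynoate is taken to give the thermodynamically preferred E enol ether, so the isolated cyclisation substrate is the E acid 14; its Z isomer 15, the form that can close, is generated in the cyclisation flask.

Remark 2: the crotonate is attached to the phenol before the two arenes are joined. The benzylating partner is then not a free para-hydroxybenzyl alcohol (quinone-methide prone), its ring is electronically damped, and no base-mediated step is needed on the lactone-bearing diarylmethane before saponification.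

Step 1
Reactants: 1 methyl 2,4-dihydroxy-3,6-dimethylbenzoate (atraric acid)
Product: 2 methyl 2,4-diisopropoxy-3,6-dimethylbenzoate
Conditions: 2-bromopropane (6 equiv), Cs2CO3 (4 equiv), DMF, 70 °C
Reagents that add atoms: 2-bromopropane, CC(C)Br
Why: Williamson ether synthesis, in which both phenoxides (the hydrogen-bonded, flanked 2-OH needs the cesium counter-ion, heat and excess halide) displace bromide while the hindered methyl ester is inert to carbonate.

Step 2
Reactants: 2 methyl 2,4-diisopropoxy-3,6-dimethylbenzoate; 3 N-methoxy-N-methylacetamide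
Product: 5 methyl 2,4-diisopropoxy-3-methyl-6-(2-oxopropyl)benzoate, via benzylic lithium species 4 (not isolated)
Conditions: LiN(iPr)2 (1.3 equiv), THF, −78 °C; then 3 (1.5 equiv), −78 → −40 °C; aq. NH4Cl, neutral work-up
Reagents that add atoms: none
Why: Lateral (benzylic) lithiation of an ortho-toluate followed by Weinreb-amide acylation, the 6-methyl being acidified by the ortho ester, the chelated tetrahedral adduct preventing over-addition and the di-ortho-substituted ester resisting self-condensation at low temperature.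

Step 3
Reactants: 5 methyl 2,4-diisopropoxy-3-methyl-6-(2-oxopropyl)benzoate
Product: 7 (3R)-6,8-diisopropoxy-3,7-dimethylisochroman-1-one, via (R)-hydroxy ester 6 (not isolated)
Conditions: Lactobacillus kefir alcohol dehydrogenase ((R)-selective), NADP+ (cat.), MgCl2 (1 mM), i-PrOH/phosphate buffer pH 7 (1:4), 30 °C; extraction; then TsOH·H2O (5 mol%), toluene, 60 °C
Reagents that add atoms: none
Why: Enzymatic asymmetric ketone reduction with anti-Prelog selectivity, the NADPH-dependent dehydrogenase delivering hydride to the si face of the methyl ketone (methyl small, arylmethyl large) to set C3 as R with isopropanol recycling the cofactor, after which acid-catalysed lactonisation (intramolecular transesterification) closes the six-membered ring without breaking the carbinol C–O bond.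

Step 4
Reactants: 8 4-hydroxy-2,6-dimethoxybenzaldehyde; 9 ethyl but-2-ynoate
Product: 10 ethyl (2E)-3-(4-formyl-3,5-dimethoxyphenoxy)but-2-enoate
Conditions: 9 (1.5 equiv), K2CO3 (0.5 equiv), DMF, 85 °C
Reagents that add atoms: none
Why: Base-mediated oxa-Michael addition of the acidic para-formyl phenol to the ynoate, reversible under these conditions so that the more stable E enol ether (aryloxy trans to the ester) should prevail, with the non-enolisable aldehyde untouched by carbonate.

Step 5
Reactants: 10 ethyl (2E)-3-(4-formyl-3,5-dimethoxyphenoxy)but-2-enoate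
Product: 11 ethyl (2E)-3-[4-(hydroxymethyl)-3,5-dimethoxyphenoxy]but-2-enoate
Conditions: NaBH4 (1.0 equiv), EtOH/THF, 0 °C; aq. NaHCO3 work-up
Reagents that add atoms: none
Why: Chemoselective borohydride reduction of the aryl aldehyde, the push–pull β-aryloxy enoate (a vinylogous carbonate) being inert to NaBH4 at 0 °C and the non-acidic work-up preserving the ionisable electron-rich benzylic alcohol.

Step 6
Reactants: 7 (3R)-6,8-diisopropoxy-3,7-dimethylisochroman-1-one; 11 ethyl (2E)-3-[4-(hydroxymethyl)-3,5-dimethoxyphenoxy]but-2-enoate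
Product: 12 ethyl (2E)-3-(4-{[(3R)-6,8-diisopropoxy-3,7-dimethyl-1-oxoisochroman-5-yl]methyl}-3,5-dimethoxyphenoxy)but-2-enoate
Conditions: 7 (1.5 equiv), TsOH·H2O (5 mol%), 1,1,1,3,3,3-hexafluoropropan-2-ol/CH2Cl2 (1:4), 0 °C → rt; 11 (1.0 equiv) added over 2 h
Reagents that add atoms: none
Why: Friedel–Crafts benzylation, in which acid ionises the 2,6-dimethoxybenzylic alcohol to a stabilised cation that attacks C5 of 7, its only unsubstituted ring carbon (ortho to the 6- and para to the 8-isopropoxy group), while the vinylogous-carbonate oxygen damps the electrophile's own ring and slow addition to excess 7 limits self-condensation and double benzylation.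

Step 7
Reactants: 12 ethyl (2E)-3-(4-{[(3R)-6,8-diisopropoxy-3,7-dimethyl-1-oxoisochroman-5-yl]methyl}-3,5-dimethoxyphenoxy)but-2-enoate
Product: 14 (2E)-3-(4-{[(3R)-6,8-diisopropoxy-3,7-dimethyl-1-oxoisochroman-5-yl]methyl}-3,5-dimethoxyphenoxy)but-2-enoic acid, via ring-opened hydroxy diacid 13 (not isolated)
Conditions: LiOH·H2O (5 equiv), THF/H2O (3:1), 45 °C; then 1 M HCl to pH 2, EtOAc, rt
Reagents that add atoms: lithium hydroxide, [Li+].[OH-]
Why: Ester saponification, in which hydroxide cleaves the ethyl ester and opens the lactone to the seco acid, and acidification liberates the crotonic acid while the δ-hydroxy acid recloses to the six-membered lactone with retention at C3 because the carbinol C–O bond is never broken.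

Step 8
Reactants: 14 (2E)-3-(4-{[(3R)-6,8-diisopropoxy-3,7-dimethyl-1-oxoisochroman-5-yl]methyl}-3,5-dimethoxyphenoxy)but-2-enoic acid
Product: 17 (3R)-5-[(5,7-dimethoxy-2-methyl-4-oxo-4H-chromen-6-yl)methyl]-6,8-diisopropoxy-3,7-dimethylisochroman-1-one, via (Z)-acid 15 (not isolated), via (Z)-mixed anhydride 16 (not isolated)
Conditions: TFAA (3 equiv), TFA/CH2Cl2 (1:4, 0.02 M), 0 °C → rt
Reagents that add atoms: none
Why: TFAA turns the acid into its mixed trifluoroacetic anhydride, and in the acidic medium the E and Z enol ethers interconvert (C2-protonation to the aryloxy-stabilised oxocarbenium ion, or rotation in the ketene-like acylium), so that the material drains through the Z form 16, the only one whose carbonyl lies cis to the aryloxy group. The arene carbon ortho to the ether oxygen attacks the acyl carbon and loss of a proton and trifluoroacetate gives the chromone, an intramolecular Friedel–Crafts acylation of the kind known for closing β-aryloxy-α,β-unsaturated acids to chromones. The pyranone closes in a 6-exo-trig manner at the anhydride carbonyl, forming C4–C4a. No stereocentre is created, and C3 of the isochromanone, remote and not enolisable, is untouched. No regioselectivity is required, because the attacked ring is symmetric about the O1–C6 axis, each ortho carbon is activated by an ortho and a para methoxy group besides the ether oxygen, and the hexasubstituted isochromanone ring has no free carbon. The mild activation without a strong Lewis acid is chosen to spare the isopropyl ethers and the acid-sensitive diarylmethane.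

Step 9
Reactants: 17 (3R)-5-[(5,7-dimethoxy-2-methyl-4-oxo-4H-chromen-6-yl)methyl]-6,8-diisopropoxy-3,7-dimethylisochroman-1-one
Product: 18 (3R)-6,8-dihydroxy-5-[(5-hydroxy-7-methoxy-2-methyl-4-oxo-4H-chromen-6-yl)methyl]-3,7-dimethylisochroman-1-one (target)
Conditions: BCl3 (1 M in CH2Cl2, 6 equiv), CH2Cl2, −78 → 0 °C; then H2O
Reagents that add atoms: none
Why: Lewis-acid ether cleavage, in which boron trichloride bound to the chromone C4 carbonyl removes the peri 5-methyl group through a six-membered chelate and dealkylates both secondary isopropyl ethers, while the unchelated 7-methoxy group, the lactone and the C3 stereocentre should be unaffected at or below 0 °C.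

Compound list
1 | methyl 2,4-dihydroxy-3,6-dimethylbenzoate (atraric acid) | COC(=O)c1c(C)cc(O)c(C)c1O | starting material
2 | methyl 2,4-diisopropoxy-3,6-dimethylbenzoate | COC(=O)c1c(C)cc(OC(C)C)c(C)c1OC(C)C | intermediate
3 | N-methoxy-N-methylacetamide | CON(C)C(C)=O | starting material
4 | methyl 6-(lithiomethyl)-2,4-diisopropoxy-3-methylbenzoate (benzylic lithium species) | [Li]Cc1cc(OC(C)C)c(C)c(OC(C)C)c1C(=O)OC | intermediate (not isolated)
5 | methyl 2,4-diisopropoxy-3-methyl-6-(2-oxopropyl)benzoate | COC(=O)c1c(CC(C)=O)cc(OC(C)C)c(C)c1OC(C)C | intermediate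
6 | methyl 6-[(2R)-2-hydroxypropyl]-2,4-diisopropoxy-3-methylbenzoate | COC(=O)c1c(C[C@@H](C)O)cc(OC(C)C)c(C)c1OC(C)C | intermediate (not isolated)
7 | (3R)-6,8-diisopropoxy-3,7-dimethylisochroman-1-one | CC(C)Oc1cc2C[C@@H](C)OC(=O)c2c(OC(C)C)c1C | intermediate
8 | 4-hydroxy-2,6-dimethoxybenzaldehyde | COc1cc(O)cc(OC)c1C=O | starting material
9 | ethyl but-2-ynoate | CC#CC(=O)OCC | starting material
10 | ethyl (2E)-3-(4-formyl-3,5-dimethoxyphenoxy)but-2-enoate | CCOC(=O)/C=C(\C)Oc1cc(OC)c(C=O)c(OC)c1 | intermediate
11 | ethyl (2E)-3-[4-(hydroxymethyl)-3,5-dimethoxyphenoxy]but-2-enoate | CCOC(=O)/C=C(\C)Oc1cc(OC)c(CO)c(OC)c1 | intermediate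
12 | ethyl (2E)-3-(4-{[(3R)-6,8-diisopropoxy-3,7-dimethyl-1-oxoisochroman-5-yl]methyl}-3,5-dimethoxyphenoxy)but-2-enoate | CCOC(=O)/C=C(\C)Oc1cc(OC)c(Cc2c(OC(C)C)c(C)c(OC(C)C)c3c2C[C@@H](C)OC3=O)c(OC)c1 | intermediate
13 | 3-({4-[(E)-(1-carboxyprop-1-en-2-yl)oxy]-2,6-dimethoxyphenyl}methyl)-2-[(2R)-2-hydroxypropyl]-4,6-diisopropoxy-5-methylbenzoic acid (ring-opened hydroxy diacid) | C/C(Oc1cc(OC)c(Cc2c(OC(C)C)c(C)c(OC(C)C)c(C(=O)O)c2C[C@@H](C)O)c(OC)c1)=C\C(=O)O | intermediate (not isolated)
14 | (2E)-3-(4-{[(3R)-6,8-diisopropoxy-3,7-dimethyl-1-oxoisochroman-5-yl]methyl}-3,5-dimethoxyphenoxy)but-2-enoic acid | C/C(Oc1cc(OC)c(Cc2c(OC(C)C)c(C)c(OC(C)C)c3c2C[C@@H](C)OC3=O)c(OC)c1)=C\C(=O)O | intermediate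
15 | (2Z)-3-(4-{[(3R)-6,8-diisopropoxy-3,7-dimethyl-1-oxoisochroman-5-yl]methyl}-3,5-dimethoxyphenoxy)but-2-enoic acid | C/C(Oc1cc(OC)c(Cc2c(OC(C)C)c(C)c(OC(C)C)c3c2C[C@@H](C)OC3=O)c(OC)c1)=C/C(=O)O | intermediate (not isolated)
16 | (2Z)-3-(4-{[(3R)-6,8-diisopropoxy-3,7-dimethyl-1-oxoisochroman-5-yl]methyl}-3,5-dimethoxyphenoxy)but-2-enoic trifluoroacetic anhydride | C/C(Oc1cc(OC)c(Cc2c(OC(C)C)c(C)c(OC(C)C)c3c2C[C@@H](C)OC3=O)c(OC)c1)=C/C(=O)OC(=O)C(F)(F)F | intermediate (not isolated)
17 | (3R)-5-[(5,7-dimethoxy-2-methyl-4-oxo-4H-chromen-6-yl)methyl]-6,8-diisopropoxy-3,7-dimethylisochroman-1-one | COc1cc2oc(C)cc(=O)c2c(OC)c1Cc1c(OC(C)C)c(C)c(OC(C)C)c2c1C[C@@H](C)OC2=O | intermediate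
18 | (3R)-6,8-dihydroxy-5-[(5-hydroxy-7-methoxy-2-methyl-4-oxo-4H-chromen-6-yl)methyl]-3,7-dimethylisochroman-1-one | COc1cc2oc(C)cc(=O)c2c(O)c1Cc1c(O)c(C)c(O)c2c1C[C@@H](C)OC2=O | target

Total step count: 9 steps. Longest linear sequence: 7 steps (steps 1, 2, 3, 6, 7, 8, 9 from atraric acid); steps 4 and 5 form the short side branch.

Steps most likely to fail

Step 8 (acylative ring closure). The E-to-Z equilibration or the acylation itself may be too slow under mild anhydride activation. Forcing it with stronger acid risks ipso-protonation and fragmentation of the electron-rich diarylmethane and premature loss of isopropyl groups. The fallback builds the pyranone by the classical route through an ortho-hydroxyaryl methyl ketone, which involves no enol ether geometry. It sets out from ester 12. Pyrrolidine in MeCN at 60 °C displaces the aryloxy group by addition–elimination and frees (3R)-5-[(4-hydroxy-2,6-dimethoxyphenyl)methyl]-6,8-diisopropoxy-3,7-dimethylisochroman-1-one F1. C-acetylation ortho to the hydroxyl (Ac2O, BF3·OEt2, 0 °C → rt; the two ortho carbons are again equivalent) should give (3R)-5-[(3-acetyl-4-hydroxy-2,6-dimethoxyphenyl)methyl]-6,8-diisopropoxy-3,7-dimethylisochroman-1-one F2. Claisen condensation with ethyl acetate (NaH, THF) should give the 1,3-diketone 1-(6-hydroxy-2,4-dimethoxy-3-{[(3R)-6,8-diisopropoxy-3,7-dimethyl-1-oxoisochroman-5-yl]methyl}phenyl)butane-1,3-dione F3. Acid cyclodehydration (TsOH, toluene, 60 °C) then comes back to the route at chromone 17.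

Step 6 (Friedel–Crafts benzylation). The benzylic cation may be consumed by the ring of its own precursor or of the product (self-condensation, double benzylation, ipso transbenzylation) faster than by the hindered C5 of 7. The fallback joins the arenes by a regiodefined, non-cationic coupling. It sets out from lactone 7 and aldehyde 10. Bromination of 7 at its only free carbon (NBS, MeCN, 0 °C → rt) gives (3R)-5-bromo-6,8-diisopropoxy-3,7-dimethylisochroman-1-one F4. Borylation (B2(OH)4, Pd(OAc)2/XPhos, KOAc, EtOH, 80 °C) gives [(3R)-6,8-diisopropoxy-3,7-dimethyl-1-oxoisochroman-5-yl]boronic acid F5. Condensation of 10 with 4-methylbenzenesulfonohydrazide (MeOH, rt) gives ethyl (2E)-3-(3,5-dimethoxy-4-{(E)-[2-(4-methylbenzenesulfonyl)hydrazinylidene]methyl}phenoxy)but-2-enoate F6. Base-promoted reductive coupling of the tosylhydrazone with the boronic acid (K2CO3, dioxane, 110 °C; diazo formation, 1,2-aryl shift from boron, protodeboronation) comes back to the route at diarylmethane 12.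

Step 3 (asymmetric reduction). The (R)-selective dehydrogenase may turn the ortho-substituted ketone over poorly or discriminate its faces insufficiently. The fallback makes the opposite carbinol and inverts it. It sets out from ketone 5. A Prelog-selective reduction (baker's yeast, sucrose, water, 30 °C) should give methyl 6-[(2S)-2-hydroxypropyl]-2,4-diisopropoxy-3-methylbenzoate F7. Mitsunobu esterification with 4-nitrobenzoic acid (PPh3, DIAD, THF, 0 °C → rt) inverts the centre to methyl 2,4-diisopropoxy-3-methyl-6-[(2R)-2-(4-nitrobenzoyloxy)propyl]benzoate F8. Methanolysis (K2CO3, MeOH, rt) releases the (R)-hydroxy ester 6, and TsOH in toluene comes back to the route at lactone 7.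

Further compounds
F1 | step 8 | (3R)-5-[(4-hydroxy-2,6-dimethoxyphenyl)methyl]-6,8-diisopropoxy-3,7-dimethylisochroman-1-one | COc1cc(O)cc(OC)c1Cc1c(OC(C)C)c(C)c(OC(C)C)c2c1C[C@@H](C)OC2=O
F2 | step 8 | (3R)-5-[(3-acetyl-4-hydroxy-2,6-dimethoxyphenyl)methyl]-6,8-diisopropoxy-3,7-dimethylisochroman-1-one | COc1cc(O)c(C(C)=O)c(OC)c1Cc1c(OC(C)C)c(C)c(OC(C)C)c2c1C[C@@H](C)OC2=O
F3 | step 8 | 1-(6-hydroxy-2,4-dimethoxy-3-{[(3R)-6,8-diisopropoxy-3,7-dimethyl-1-oxoisochroman-5-yl]methyl}phenyl)butane-1,3-dione | COc1cc(O)c(C(=O)CC(C)=O)c(OC)c1Cc1c(OC(C)C)c(C)c(OC(C)C)c2c1C[C@@H](C)OC2=O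
F4 | step 6 | (3R)-5-bromo-6,8-diisopropoxy-3,7-dimethylisochroman-1-one | CC(C)Oc1c(Br)c2C[C@@H](C)OC(=O)c2c(OC(C)C)c1C
F5 | step 6 | [(3R)-6,8-diisopropoxy-3,7-dimethyl-1-oxoisochroman-5-yl]boronic acid | CC(C)Oc1c(B(O)O)c2C[C@@H](C)OC(=O)c2c(OC(C)C)c1C
F6 | step 6 | ethyl (2E)-3-(3,5-dimethoxy-4-{(E)-[2-(4-methylbenzenesulfonyl)hydrazinylidene]methyl}phenoxy)but-2-enoate | CCOC(=O)/C=C(\C)Oc1cc(OC)c(/C=N/NS(=O)(=O)c2ccc(C)cc2)c(OC)c1
F7 | step 3 | methyl 6-[(2S)-2-hydroxypropyl]-2,4-diisopropoxy-3-methylbenzoate | COC(=O)c1c(C[C@H](C)O)cc(OC(C)C)c(C)c1OC(C)C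
F8 | step 3 | methyl 2,4-diisopropoxy-3-methyl-6-[(2R)-2-(4-nitrobenzoyloxy)propyl]benzoate | COC(=O)c1c(C[C@@H](C)OC(=O)c2ccc(cc2)[N+](=O)[O-])cc(OC(C)C)c(C)c1OC(C)C
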